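**Assumptions.** The SMILES is read as the trans isomer, (3R,4S) in 3,4‑dihydronaphthalene‑2‑carbaldehyde numbering, which is (1S,2R) in 1,2‑dihydronaphthalene numbering (aryl carbon = C1). Succinaldehyde is made fresh from 2,5‑dimethoxytetrahydrofuran. The route is a proposal and has not been run; the stereochemical outcome of Step 6 is predicted from an enamine model, not demonstrated.

## Retrosynthetic overview

1. Vitedoin A ⇐ TIPS ether 9 ⇐ dialdehyde 8, by desilylation and chemoselective reduction of the saturated C2–CHO.
2. 8 ⇐ lactol 5 + succinaldehyde: a new one‑pot asymmetric 1,6‑addition/aldol condensation forms C1–C2 and C3=C4, the carbocycle and both stereocentres.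
3. 5 ⇐ two vanillin units, joined at C2 of vanillin (between CHO and OMe) by directed ortho‑lithiation and addition to a second vanillin aldehyde.
4. Ring order: both arenes are bought (vanillin ×2); a temporary phthalan lactol ring forms in Step 3 and is opened in Step 6, where the dihydronaphthalene ring is formed last.

## Route

**Step 1**
Reactants: 1, vanillin
Product: 2, 3‑methoxy‑4‑[(triisopropylsilyl)oxy]benzaldehyde
Conditions: TIPSCl, imidazole, DMF, rt
Reagents that add atoms: TIPSCl, CC(C)[Si](Cl)(C(C)C)C(C)C
Why: Standard phenol silylation; the bulky TIPS ether survives BuLi and later blocks the position ortho to it.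

**Step 2**
Reactants: 1, vanillin
Product: 3, 4‑(allyloxy)‑3‑methoxybenzaldehyde
Conditions: allyl bromide, K2CO3, DMF, 50 °C
Reagents that add atoms: allyl bromide, C=CCBr
Why: Williamson etherification; allyl is removable later by Pd(0) without touching the aryl TIPS ether.

**Step 3**
Reactants: 2, TIPS‑vanillin; 3, O‑allylvanillin
Product: 4, 3‑[4‑(allyloxy)‑3‑methoxyphenyl]‑4‑methoxy‑5‑[(triisopropylsilyl)oxy]‑1,3‑dihydroisobenzofuran‑1‑ol (racemic, mixture of lactol epimers)
Conditions: LiN(Me)CH2CH2NMe2, THF, −20 °C; n‑BuLi (2.5 equiv), −20 °C; then 3 (3 equiv), −78 °C → rt; aq NH4Cl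
Reagents that add atoms: none (all atoms come from 2 and 3)
Why: Directed ortho‑metalation through an in situ α‑amino alkoxide: the CHO is masked and lithiation occurs at C2, flanked by both directing groups (TIPS shields C5); the aryllithium adds to 3, and on workup the regenerated CHO closes onto the new benzhydrol as the lactol. Both stereocentres of 4 are erased in Step 6.

**Step 4**
Reactants: 4, O‑allyl lactol
Product: 5, 3‑(4‑hydroxy‑3‑methoxyphenyl)‑4‑methoxy‑5‑[(triisopropylsilyl)oxy]‑1,3‑dihydroisobenzofuran‑1‑ol
Conditions: Pd(PPh3)4 (3 mol %), morpholine, THF, rt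
Reagents that add atoms: none
Why: Tsuji–Trost‑type deallylation under near‑neutral conditions frees only the pendant phenol; the lactol and aryl TIPS ether are untouched.

**Step 5**
Reactants: 6, 2,5‑dimethoxytetrahydrofuran
Product: 7, succinaldehyde
Conditions: H2O, 90 °C; distil
Reagents that add atoms: water, O
Why: Acetal hydrolysis in hot water, the usual preparation of fresh monomeric succinaldehyde.

**Step 6 (key step, new)**
Reactants: 5, phenol lactol; 7, succinaldehyde (3 equiv, slow addition)
Product: 8, (1S,2R)‑1‑(4‑hydroxy‑3‑methoxyphenyl)‑8‑methoxy‑7‑[(triisopropylsilyl)oxy]‑1,2‑dihydronaphthalene‑2,3‑dicarbaldehyde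
Conditions: (R)‑α,α‑diphenylprolinol TMS ether (20 mol %), ClCH2CO2H (30 mol %), CH2Cl2, rt → 40 °C
Reagents that add atoms: none (5 + 7 − 2 H2O)
Why: Proposed new method: an amine/Brønsted‑acid‑catalysed asymmetric formal [4+2] annulation of succinaldehyde with an in situ ortho‑formylaryl p‑quinone methide. Acid ionises the doubly benzylic C3–O bond of 5 (pushed by the para‑OH) to give the p‑quinone methide and release the aryl CHO. The (R)‑catalyst E‑enamine of succinaldehyde attacks the exocyclic carbon from its unshielded face, which sets C2 = R; a synclinal approach like that in enamine–nitroalkene Michael additions is expected to give C1 = S (trans). The second CHO then undergoes amine‑mediated 6‑membered intramolecular aldol condensation onto the aryl CHO, made irreversible by dehydration to the conjugated enal. Closest known reaction types: enamine‑catalysed 1,6‑addition of aldehydes to stable p‑quinone methides, SN1‑type α‑alkylation of aldehydes with benzhydrols, and succinaldehyde Michael/aldol‑condensation annulations.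

**Step 7**
Reactants: 8, dialdehyde
Product: 9, (3R,4S)‑4‑(4‑hydroxy‑3‑methoxyphenyl)‑3‑(hydroxymethyl)‑5‑methoxy‑6‑[(triisopropylsilyl)oxy]‑3,4‑dihydronaphthalene‑2‑carbaldehyde
Conditions: NaBH4 (0.5 equiv), EtOH/CH2Cl2 (3:7), −78 °C; chromatography to remove any cis isomer
Reagents that add atoms: none (hydride only)
Why: Chemoselective borohydride reduction: the saturated aldehyde is far more electrophilic than the enal, which is deactivated by conjugation to the para‑silyloxy arene; C2 is no longer epimerisable afterwards.

**Step 8**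
Reactants: 9, TIPS ether
Product: 10, vitedoin A, (3R,4S)‑6‑hydroxy‑4‑(4‑hydroxy‑3‑methoxyphenyl)‑3‑(hydroxymethyl)‑5‑methoxy‑3,4‑dihydronaphthalene‑2‑carbaldehyde
Conditions: TBAF, AcOH, THF, 0 °C
Reagents that add atoms: none
Why: Buffered fluoride cleavage of the aryl silyl ether; the enal, primary alcohol and both stereocentres are unaffected.

## Compound list

1 | vanillin | COc1cc(C=O)ccc1O | starting material
2 | 3‑methoxy‑4‑[(triisopropylsilyl)oxy]benzaldehyde | COc1cc(C=O)ccc1O[Si](C(C)C)(C(C)C)C(C)C | intermediate
3 | 4‑(allyloxy)‑3‑methoxybenzaldehyde | COc1cc(C=O)ccc1OCC=C | intermediate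
4 | 3‑[4‑(allyloxy)‑3‑methoxyphenyl]‑4‑methoxy‑5‑[(triisopropylsilyl)oxy]‑1,3‑dihydroisobenzofuran‑1‑ol (racemic, epimer mixture) | OC1OC(c2ccc(OCC=C)c(OC)c2)c2c1ccc(O[Si](C(C)C)(C(C)C)C(C)C)c2OC | intermediate
5 | 3‑(4‑hydroxy‑3‑methoxyphenyl)‑4‑methoxy‑5‑[(triisopropylsilyl)oxy]‑1,3‑dihydroisobenzofuran‑1‑ol (racemic, epimer mixture) | OC1OC(c2ccc(O)c(OC)c2)c2c1ccc(O[Si](C(C)C)(C(C)C)C(C)C)c2OC | intermediate
6 | 2,5‑dimethoxytetrahydrofuran | COC1CCC(OC)O1 | starting material
7 | succinaldehyde | O=CCCC=O | intermediate
8 | (1S,2R)‑1‑(4‑hydroxy‑3‑methoxyphenyl)‑8‑methoxy‑7‑[(triisopropylsilyl)oxy]‑1,2‑dihydronaphthalene‑2,3‑dicarbaldehyde | COc1cc([C@H]2c3c(ccc(O[Si](C(C)C)(C(C)C)C(C)C)c3OC)C=C(C=O)[C@@H]2C=O)ccc1O | intermediate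
9 | (3R,4S)‑4‑(4‑hydroxy‑3‑methoxyphenyl)‑3‑(hydroxymethyl)‑5‑methoxy‑6‑[(triisopropylsilyl)oxy]‑3,4‑dihydronaphthalene‑2‑carbaldehyde | COc1cc([C@H]2c3c(ccc(O[Si](C(C)C)(C(C)C)C(C)C)c3OC)C=C(C=O)[C@@H]2CO)ccc1O | intermediate
10 | vitedoin A | COc1cc([C@H]2c3c(ccc(O)c3OC)C=C(C=O)[C@@H]2CO)ccc1O | target

## Summary

Total steps: 8. Longest linear sequence: 6 (Steps 1, 3, 4, 6, 7, 8).

**Steps most likely to fail**

1. **Step 6 (proposed new annulation).** Risks are low trans/cis selectivity at C1, diversion of 5 to the isobenzofuran, and succinaldehyde self‑aldol. Fallback (known chemistry, auxiliary control):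
   - Quench lithiated 2 with I2, Heck‑couple the 2‑iodo aldehyde with an N‑acryloyl Evans oxazolidinone, and mask the CHO as its dimethyl acetal.
   - Set C1 by CuBr·SMe2‑mediated conjugate addition of 4‑TIPSO‑3‑methoxyphenylmagnesium bromide.
   - Set C2 by auxiliary‑controlled enolate allylation, with the auxiliary enantiomer chosen for each step to give 1S,2R.
   - LiBH4 gives the C2–CH2OH; ozonolysis of the allyl group, acetal hydrolysis and piperidinium acetate aldol condensation close the ring.

2. **Step 3 (α‑amino alkoxide lithiation/addition).** Risks are incomplete or mis‑sited lithiation and loss of 3 to excess BuLi. Fallback: the classical amide route to the same lactol. Make 4‑TIPSO‑3‑methoxy‑N,N‑diethylbenzamide from vanillic acid, lithiate with s‑BuLi/TMEDA between CONEt2 and OMe, add to 3, lactonise with acid to the 3‑arylphthalide, and reduce with DIBAL‑H to 4.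

3. **Step 7 (CHO versus enal selectivity).** Fallback: reduce both aldehydes to the diol (NaBH4, CeCl3), then re‑oxidise only the allylic/benzylic‑conjugated alcohol with activated MnO2.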